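All constants stand for no real mixture; what happens was integrated by code.

If the dissolved gas stands near saturation, the starting material faces steady first-order losses, and a quick number needs little more.

starting material 0.50 M; gas phase 110 mM (held); protic impurity 0.500 M; time 40 min

- south-west: doubling the transfer coefficient of step 1, all else as stated
- south-east: doubling the saturation concentration of gas phase, all else as stated

- the target standing at 40 min, as a percentage of the starting material charged
- the change that raises the amount of target at 40 min, in percent of the starting material charged most ("none" if none brings more than 2 percentage points) (south-west / south-east / none)
- amount of target at 40 min, in percent of the starting material charged, after south-east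

- at the start none of the gas is dissolved
- run time (flask): 40 min

    gas phase ⇌ dissolved gas, rate k1*(csat - [dissolved gas]) (k1 = 0.296 min⁻¹, csat = 110 mM)
    starting material + dissolved gas → target (k2 = 0.131 M⁻¹ min⁻¹)
    starting material → side product (k3 = 0.00118 min⁻¹)
    target ⇌ isomer of the product (K4 = 0.34, k4 = 0.0114 min⁻¹)
    starting material + protic impurity → quenched substrate (k5 = 0.0891 M⁻¹ min⁻¹)

Transfer renews the dissolved gas at 0.296 min⁻¹, while the starting material spends it at 0.0655 min⁻¹, which is slower. The dissolved gas is therefore the concentration that sets the order: taken at saturation, it makes the target step pseudo-first-order in starting material. The protic impurity is taken at its charge, which is a cruder assumption. The starting material then disappears at 0.0601 min⁻¹. The gas share, the part of the lost starting material that goes to target, is 24.0%.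

By 40 min, 91.0% of the charge is lost. Target is taken as half the run old on average, so forward isomerisation leaves 79.6% of it. That gives 17.4%.

Doubling the saturation concentration lifts the share to 38.7% and the loss to 94.9%, giving 29.2%. Faster transfer trims a lag of 3.38 min, shorter than the run. The choice is south-east.

The forecast gives 17.8% (16.5% to 19%), a little above this reckoning. It chooses south-east and gives 29.3% (27% to 31%), holding that “faster transfer only shortens a brief lag”.

The simulation gives 17.8%, chooses south-east with 12 percentage points against 1.6 points for south-west, and gives 29.6%.

At 9.29 min in the flask, the protic impurity uses starting material 2.7 times as fast as the dissolved gas does. At 40.0 min the flask holds 56.9% quenched substrate and 17.8% target.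

With 0.30 M of protic impurity, the gas share becomes 34.1%. With 81.6% lost and the same isomerisation, it gives 22.1%. That neighbour holds 22.3%.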